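**Retrosynthetic overview**
1. Target ⇐ bis-silyl ether 28; the enone comes from an alkenylchromium addition to a neopentyl aldehyde followed by oxidation.
2. Keto aldehyde 22 ⇐ glycol cleavage of a bicyclo[3.3.0]octane-2,3-diol: the two carbonyl arms on the vicinal quaternary carbons are the two halves of a cut cyclopentane ring.
3. Diol ⇐ Z-allylbarium + α-silyloxy ketone 8 ⇐ enantioselective deprotonation of meso cis-1,5-dimethylbicyclo[3.3.0]octan-3-one (key step: one proton removal fixes both quaternary centres).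
4. Meso ketone ⇐ 1,2-dimethylcyclopentene by dichloroketene [2+2] and CH2N2 ring expansion; side chain ⇐ Negishi coupling of a benzylzinc with (Z)-3-iodo-2-methylprop-2-en-1-ol.
5. Ring order: the cyclopentane of 1 is kept throughout; a cyclobutanone is fused on (step 1), expanded to a second cyclopentanone (step 2), and that ring is cut open in step 12; the arene is bought.

Assumption: the lithium amide from (R,R)-bis(1-phenylethyl)amine is taken to remove the proton next to the bridgehead that becomes the acyl-bearing carbon, giving (1R,5S)-6; if the sense is found opposite, the (S,S)-amine is used and nothing else changes.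

Abbreviation: Ar = 2,5-bis(tert-butyldimethylsilyloxy)-3-methylphenyl.

**Route**

Step 1
Reactants: 1 1,2-dimethylcyclopentene
Product: 2 (±)-cis-7,7-dichloro-1,5-dimethylbicyclo[3.2.0]heptan-6-one
Conditions: Cl3CCOCl, activated Zn dust, POCl3, Et2O, sonication, 20 °C
Reagents that add atoms: trichloroacetyl chloride, ClC(Cl)(Cl)C(Cl)=O
Why: Ketene–alkene [2+2] cycloaddition (Staudinger type, Krepski–Hassner conditions): dichloroketene made in the flask adds suprafacially to the electron-rich tetrasubstituted alkene, so the cis ring fusion and both methyl-bearing quaternary carbons are fixed at once with no regiochemical question (the product is racemic, which does not matter because step 3 gives a meso compound).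

Step 2
Reactants: 2 (±)-cis-7,7-dichloro-1,5-dimethylbicyclo[3.2.0]heptan-6-one
Product: 3 (±)-cis-2,2-dichloro-1,5-dimethylbicyclo[3.3.0]octan-3-one
Conditions: CH2N2, Et2O, MeOH (cat.), 0 °C → rt
Reagents that add atoms: diazomethane, C=[N+]=[N-]
Why: Regioselective diazomethane ring expansion of an α,α-dichlorocyclobutanone (Greene three-carbon annulation): only the non-chlorinated, electron-richer bridgehead carbon migrates, which places the new CH2 between that carbon and the carbonyl without touching the quaternary centres.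

Step 3
Reactants: 3 (±)-cis-2,2-dichloro-1,5-dimethylbicyclo[3.3.0]octan-3-one
Product: 4 cis-1,5-dimethylbicyclo[3.3.0]octan-3-one (meso)
Conditions: Zn dust, AcOH, 70 °C
Reagents that add atoms: none
Why: Zinc-mediated reductive dehalogenation of the α,α-dichloro ketone gives a ketone with a mirror plane through C3 and C7, so it is meso and its two α-methylene groups are enantiotopic.

Step 4
Reactants: 4 cis-1,5-dimethylbicyclo[3.3.0]octan-3-one
Product: 6 (1R,5S)-1,5-dimethyl-3-(trimethylsilyloxy)bicyclo[3.3.0]oct-2-ene, via lithium enolate 5 (not isolated)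
Conditions: (R,R)-bis(1-phenylethyl)amine·HCl, n-BuLi (2 equiv), THF, −78 → 0 °C; then TMSCl and 4, −100 °C (in situ quench)
Reagents that add atoms: chlorotrimethylsilane, C[Si](C)(C)Cl
Why: Enantioselective deprotonation (Simpkins–Koga chiral lithium amide desymmetrisation with internal silyl quench): the homochiral amide distinguishes the two enantiotopic α-methylene groups of the meso ketone, so this single proton removal fixes the absolute configuration of both existing quaternary carbons, with the sense taken from the stated assumption and an expected ee near 90% that is carried unchanged to 29.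

Step 5
Reactants: 6 (1R,5S)-1,5-dimethyl-3-(trimethylsilyloxy)bicyclo[3.3.0]oct-2-ene
Product: 8 (1S,2R,5S)-1,5-dimethyl-2-(trimethylsilyloxy)bicyclo[3.3.0]octan-3-one, via silyloxy epoxide 7 (not isolated)
Conditions: mCPBA, hexane, −15 °C → rt; filter, concentrate
Reagents that add atoms: 3-chloroperoxybenzoic acid, OOC(=O)c1cccc(Cl)c1
Why: Rubottom oxidation: the peracid epoxidises the enol ether on the outer face and the silyloxy oxirane opens with 1,4-silyl shift to the α-silyloxy ketone, so the new C2 centre is R (oxygen cis to the angular methyls), although its configuration is immaterial because C2 becomes a carbonyl carbon in step 12.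

Step 6
Reactants: 9 2,6-dimethylbenzene-1,4-diol
Product: 10 1,4-bis(tert-butyldimethylsilyloxy)-2,6-dimethylbenzene
Conditions: TBSCl, imidazole, DMF, rt → 40 °C
Reagents that add atoms: tert-butyldimethylsilyl chloride, CC(C)(C)[Si](C)(C)Cl
Why: Imidazole-promoted silylation protects both phenols as aryl silyl ethers that survive the radical bromination, organozinc, organobarium, Pb(OAc)4 and CrCl2 steps and are removed by fluoride at the end.

Step 7
Reactants: 10 1,4-bis(tert-butyldimethylsilyloxy)-2,6-dimethylbenzene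
Product: 11 2-(bromomethyl)-1,4-bis(tert-butyldimethylsilyloxy)-6-methylbenzene
Conditions: NBS (0.95 equiv), AIBN (cat.), PhCF3, 80 °C
Reagents that add atoms: N-bromosuccinimide, O=C1CCC(=O)N1Br
Why: Wohl–Ziegler benzylic bromination: the two methyl groups are equivalent, the free ring positions are flanked by a methyl and a bulky silyloxy group so radical substitution at the benzylic carbon outruns ring bromination, and sub-stoichiometric NBS limits double bromination.

Step 8
Reactants: 12 prop-2-yn-1-ol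
Product: 14 (2Z)-3-iodo-2-methylprop-2-en-1-ol, via alkenylmagnesium alkoxide 13 (not isolated)
Conditions: MeMgBr (2.5 equiv), CuI (10 mol %), THF, −10 °C → rt; then I2, −10 °C
Reagents that add atoms: methylmagnesium bromide, C[Mg]Br; iodine, [I][I]
Why: Copper-catalysed anti-carbomagnesiation of a propargylic alkoxide (Duboudin–Jousseaume reaction): methyl goes to C2 and magnesium to C3 within a five-membered chelate that holds magnesium cis to the CH2O group, and iodinolysis with retention gives only the Z-alkenyl iodide.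

Step 9
Reactants: 11 2-(bromomethyl)-1,4-bis(tert-butyldimethylsilyloxy)-6-methylbenzene; 14 (2Z)-3-iodo-2-methylprop-2-en-1-ol
Product: 16 (2Z)-4-Ar-2-methylbut-2-en-1-ol, via benzylzinc bromide 15 (not isolated)
Conditions: Zn dust, LiCl, THF, 0 °C → rt (1.3 equiv of 15); then 14, Pd(PPh3)4 (3 mol %), THF, rt
Reagents that add atoms: none
Why: Negishi coupling: zinc insertion into the benzylic bromide gives a mild organozinc that tolerates the silyl ethers and the free hydroxyl, and the palladium-catalysed sp3–sp2 coupling proceeds with retention at the alkenyl iodide so that CH2Ar ends cis to CH2OH (Z).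

Step 10
Reactants: 16 (2Z)-4-Ar-2-methylbut-2-en-1-ol
Product: 18 (2Z)-4-Ar-1-chloro-2-methylbut-2-ene, via allylic mesylate 17 (not isolated)
Conditions: MsCl, LiCl, 2,4,6-collidine, DMF, 0 °C
Reagents that add atoms: lithium chloride, [Li+].[Cl-]
Why: Collington–Meyers chlorination: mesylation followed by SN2 displacement with chloride at the primary allylic carbon gives the chloride without allylic transposition or Z-to-E isomerisation.

Step 11
Reactants: 8 (1S,2R,5S)-1,5-dimethyl-2-(trimethylsilyloxy)bicyclo[3.3.0]octan-3-one; 18 (2Z)-4-Ar-1-chloro-2-methylbut-2-ene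
Product: 21 (1S,2R,3S,5S)-3-[(2Z)-4-Ar-2-methylbut-2-en-1-yl]-1,5-dimethylbicyclo[3.3.0]octane-2,3-diol, via allylbarium chloride 19 (not isolated), via silyl ether adduct 20 (not isolated)
Conditions: BaI2, Li biphenylide (2 equiv), THF, rt; 18, −78 °C; 8, −78 °C; then citric acid, MeOH, rt
Reagents that add atoms: none
Why: Yamamoto allylbarium carbonyl addition: the allylbarium formed at −78 °C is configurationally stable and attacks the ketone through its unsubstituted CH2 terminus, keeping the Z-alkene, while the new C3 carbinol centre (attack expected anti to the neighbouring silyloxy group, giving the cis-diol) is irrelevant because both C3 epimers are cleaved in step 12, and acidic methanolysis removes the labile trimethylsilyl ether.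

Step 12
Reactants: 21 (1S,2R,3S,5S)-3-[(2Z)-4-Ar-2-methylbut-2-en-1-yl]-1,5-dimethylbicyclo[3.3.0]octane-2,3-diol
Product: 22 (1S,2S)-2-[(4Z)-6-Ar-4-methyl-2-oxohex-4-en-1-yl]-1,2-dimethylcyclopentane-1-carbaldehyde
Conditions: Pb(OAc)4, CH2Cl2, −20 → 0 °C; used crude
Reagents that add atoms: none
Why: Criegee glycol cleavage: Pb(OAc)4 cleaves cis- and trans-cyclopentane-1,2-diols alike, turning C3 into the β,γ-unsaturated ketone and C2 into the neopentyl aldehyde under cold neutral conditions that neither move the Z-alkene into conjugation nor touch the two quaternary stereocentres.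

Step 13
Reactants: 23 2-methylbut-3-yn-2-ol
Product: 25 (3E)-4-iodo-2-methylbut-3-en-2-ol, via alkenylstannane 24 (not isolated)
Conditions: Bu3SnH, PdCl2(PPh3)2 (2 mol %), THF, 0 °C → rt; then I2, CH2Cl2, 0 °C
Reagents that add atoms: iodine, [I][I]
Why: Palladium-catalysed syn-hydrostannation puts tin on the terminal carbon trans to the bulky tertiary carbinol (E), and iododestannylation proceeds with retention to the E-alkenyl iodide.

Step 14
Reactants: 22 (1S,2S)-2-[(4Z)-6-Ar-4-methyl-2-oxohex-4-en-1-yl]-1,2-dimethylcyclopentane-1-carbaldehyde; 25 (3E)-4-iodo-2-methylbut-3-en-2-ol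
Product: 27 (4Z)-6-Ar-1-[(1S,2S)-2-[(2E)-1,4-dihydroxy-4-methylpent-2-en-1-yl]-1,2-dimethylcyclopentyl]-4-methylhex-4-en-2-one (both carbinol epimers), via alkenylchromium dichloride 26 (not isolated)
Conditions: CrCl2 (6 equiv), NiCl2 (2 mol %), DMSO, rt
Reagents that add atoms: none
Why: Nozaki–Hiyama–Kishi coupling: the alkenylchromium species adds only to the aldehyde, tolerating the enolisable ketone and the free tertiary hydroxyl and keeping the E-geometry, and the new carbinol centre is formed unselectively but is oxidised away in step 15.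

Step 15
Reactants: 27 (4Z)-6-Ar-1-[(1S,2S)-2-[(2E)-1,4-dihydroxy-4-methylpent-2-en-1-yl]-1,2-dimethylcyclopentyl]-4-methylhex-4-en-2-one
Product: 28 (2E)-1-[(1S,2S)-2-[(4Z)-6-Ar-4-methyl-2-oxohex-4-en-1-yl]-1,2-dimethylcyclopentyl]-4-hydroxy-4-methylpent-2-en-1-one
Conditions: Dess–Martin periodinane, CH2Cl2, 0 °C → rt
Reagents that add atoms: none
Why: Dess–Martin oxidation converts the secondary allylic alcohol (which equilibrates with its cyclic hemiketal, so the open form is drained) into the E-enone, while the tertiary alcohol, the silyl ethers and the skipped Z-alkene are inert.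

Step 16
Reactants: 28 (2E)-1-[(1S,2S)-2-[(4Z)-6-Ar-4-methyl-2-oxohex-4-en-1-yl]-1,2-dimethylcyclopentyl]-4-hydroxy-4-methylpent-2-en-1-one
Product: 29 (2E)-1-[(1S,2S)-2-[(4Z)-6-(2,5-dihydroxy-3-methylphenyl)-4-methyl-2-oxohex-4-en-1-yl]-1,2-dimethylcyclopentyl]-4-hydroxy-4-methylpent-2-en-1-one
Conditions: TBAF, AcOH (1:1), THF, 0 °C → rt, argon
Reagents that add atoms: none
Why: Fluoride-mediated cleavage of the two aryl silyl ethers, buffered with acetic acid and run under argon so that neither enolate chemistry (conjugation of the β,γ-enone, aldol or Michael closure of the 1,5-diketone) nor air oxidation of the hydroquinone intervenes, releases the target without affecting any stereocentre.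

**Compound list**
1 | 1,2-dimethylcyclopentene | CC1=C(C)CCC1 | starting material
2 | (±)-cis-7,7-dichloro-1,5-dimethylbicyclo[3.2.0]heptan-6-one (racemate, one enantiomer drawn) | C[C@@]12CCC[C@]1(C)C(Cl)(Cl)C2=O | intermediate
3 | (±)-cis-2,2-dichloro-1,5-dimethylbicyclo[3.3.0]octan-3-one (racemate, one enantiomer drawn) | C[C@@]12CCC[C@]1(C)C(Cl)(Cl)C(=O)C2 | intermediate
4 | cis-1,5-dimethylbicyclo[3.3.0]octan-3-one (meso) | C[C@@]12CCC[C@]1(C)CC(=O)C2 | intermediate
5 | lithium (1R,5S)-1,5-dimethylbicyclo[3.3.0]oct-2-en-3-olate | C2[C@]1(C)CCC[C@]1(C)C=C2O[Li] | intermediate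
6 | (1R,5S)-1,5-dimethyl-3-(trimethylsilyloxy)bicyclo[3.3.0]oct-2-ene | C2[C@]1(C)CCC[C@]1(C)C=C2O[Si](C)(C)C | intermediate
7 | (1S,5S)-2,3-epoxy-1,5-dimethyl-3-(trimethylsilyloxy)bicyclo[3.3.0]octane, oxirane oxygen cis to both methyl groups | C2[C@]1(C)CCC[C@]1(C)[C@H]3O[C@@]23O[Si](C)(C)C | intermediate
8 | (1S,2R,5S)-1,5-dimethyl-2-(trimethylsilyloxy)bicyclo[3.3.0]octan-3-one | C2[C@]1(C)CCC[C@]1(C)[C@@H](O[Si](C)(C)C)C2=O | intermediate
9 | 2,6-dimethylbenzene-1,4-diol | Cc1cc(O)cc(C)c1O | starting material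
10 | 1,4-bis(tert-butyldimethylsilyloxy)-2,6-dimethylbenzene | Cc1cc(O[Si](C)(C)C(C)(C)C)cc(C)c1O[Si](C)(C)C(C)(C)C | intermediate
11 | 2-(bromomethyl)-1,4-bis(tert-butyldimethylsilyloxy)-6-methylbenzene | BrCc1cc(O[Si](C)(C)C(C)(C)C)cc(C)c1O[Si](C)(C)C(C)(C)C | intermediate
12 | prop-2-yn-1-ol | OCC#C | starting material
13 | bromomagnesium (2Z)-3-(bromomagnesio)-2-methylprop-2-en-1-olate (chelated) | Br[Mg]/C=C(C)\CO[Mg]Br | intermediate
14 | (2Z)-3-iodo-2-methylprop-2-en-1-ol | OC/C(C)=C\I | intermediate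
15 | [2,5-bis(tert-butyldimethylsilyloxy)-3-methylbenzyl]zinc bromide | Br[Zn]Cc1cc(O[Si](C)(C)C(C)(C)C)cc(C)c1O[Si](C)(C)C(C)(C)C | intermediate
16 | (2Z)-4-[2,5-bis(tert-butyldimethylsilyloxy)-3-methylphenyl]-2-methylbut-2-en-1-ol | OC/C(C)=C\Cc1cc(O[Si](C)(C)C(C)(C)C)cc(C)c1O[Si](C)(C)C(C)(C)C | intermediate
17 | (2Z)-4-[2,5-bis(tert-butyldimethylsilyloxy)-3-methylphenyl]-2-methylbut-2-en-1-yl methanesulfonate | CS(=O)(=O)OC/C(C)=C\Cc1cc(O[Si](C)(C)C(C)(C)C)cc(C)c1O[Si](C)(C)C(C)(C)C | intermediate
18 | (2Z)-4-[2,5-bis(tert-butyldimethylsilyloxy)-3-methylphenyl]-1-chloro-2-methylbut-2-ene | ClC/C(C)=C\Cc1cc(O[Si](C)(C)C(C)(C)C)cc(C)c1O[Si](C)(C)C(C)(C)C | intermediate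
19 | [(2Z)-4-[2,5-bis(tert-butyldimethylsilyloxy)-3-methylphenyl]-2-methylbut-2-en-1-yl]barium chloride | Cl[Ba]C/C(C)=C\Cc1cc(O[Si](C)(C)C(C)(C)C)cc(C)c1O[Si](C)(C)C(C)(C)C | intermediate
20 | (1S,2R,3S,5S)-3-[(2Z)-4-Ar-2-methylbut-2-en-1-yl]-1,5-dimethyl-2-(trimethylsilyloxy)bicyclo[3.3.0]octan-3-ol (major C3 epimer drawn) | C2[C@]1(C)CCC[C@]1(C)[C@@H](O[Si](C)(C)C)[C@]2(O)C/C(C)=C\Cc1cc(O[Si](C)(C)C(C)(C)C)cc(C)c1O[Si](C)(C)C(C)(C)C | intermediate
21 | (1S,2R,3S,5S)-3-[(2Z)-4-Ar-2-methylbut-2-en-1-yl]-1,5-dimethylbicyclo[3.3.0]octane-2,3-diol (major C3 epimer drawn; the other is cleaved to the same 22) | C2[C@]1(C)CCC[C@]1(C)[C@@H](O)[C@]2(O)C/C(C)=C\Cc1cc(O[Si](C)(C)C(C)(C)C)cc(C)c1O[Si](C)(C)C(C)(C)C | intermediate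
22 | (1S,2S)-2-[(4Z)-6-Ar-4-methyl-2-oxohex-4-en-1-yl]-1,2-dimethylcyclopentane-1-carbaldehyde | C/C(=C/Cc1cc(O[Si](C)(C)C(C)(C)C)cc(C)c1O[Si](C)(C)C(C)(C)C)CC(=O)C[C@]1(C)CCC[C@]1(C)C=O | intermediate
23 | 2-methylbut-3-yn-2-ol | CC(C)(O)C#C | starting material
24 | (3E)-2-methyl-4-(tributylstannyl)but-3-en-2-ol | CC(C)(O)/C=C/[Sn](CCCC)(CCCC)CCCC | intermediate
25 | (3E)-4-iodo-2-methylbut-3-en-2-ol | CC(C)(O)/C=C/I | intermediate
26 | [(1E)-3-hydroxy-3-methylbut-1-en-1-yl]chromium dichloride | CC(C)(O)/C=C/[Cr](Cl)Cl | intermediate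
27 | (4Z)-6-Ar-1-[(1S,2S)-2-[(2E)-1,4-dihydroxy-4-methylpent-2-en-1-yl]-1,2-dimethylcyclopentyl]-4-methylhex-4-en-2-one (carbinol centre unassigned, both epimers) | C/C(=C/Cc1cc(O[Si](C)(C)C(C)(C)C)cc(C)c1O[Si](C)(C)C(C)(C)C)CC(=O)C[C@]1(C)CCC[C@]1(C)C(O)/C=C/C(C)(C)O | intermediate
28 | (2E)-1-[(1S,2S)-2-[(4Z)-6-Ar-4-methyl-2-oxohex-4-en-1-yl]-1,2-dimethylcyclopentyl]-4-hydroxy-4-methylpent-2-en-1-one | C/C(=C/Cc1cc(O[Si](C)(C)C(C)(C)C)cc(C)c1O[Si](C)(C)C(C)(C)C)CC(=O)C[C@]1(C)CCC[C@]1(C)C(=O)/C=C/C(C)(C)O | intermediate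
29 | (2E)-1-[(1S,2S)-2-[(4Z)-6-(2,5-dihydroxy-3-methylphenyl)-4-methyl-2-oxohex-4-en-1-yl]-1,2-dimethylcyclopentyl]-4-hydroxy-4-methylpent-2-en-1-one | C/C(=C/Cc1cc(O)cc(C)c1O)CC(=O)C[C@]1(C)CCC[C@]1(C)C(=O)/C=C/C(C)(C)O | target

**Totals**
Total steps: 16. Longest linear sequence: 10 (steps 1, 2, 3, 4, 5, 11, 12, 14, 15, 16).

**Three steps most likely to fail**

Step 4 (enantioselective deprotonation). The chiral amide has precedent on the parent cis-bicyclo[3.3.0]octan-3-ones but not on this angularly dimethylated ketone. Both the ee and the sense are therefore unproven, and the ee of 6 is the ee of 29. Fallback, setting out from 4 and returning at 8: α-acetoxylation of 4 with Pb(OAc)4 and BF3·OEt2 in benzene/AcOH gives racemic 2-acetoxy-1,5-dimethylbicyclo[3.3.0]octan-3-one F1 (one regioisomer, since the two α-methylenes of the meso ketone are equivalent). A lipase (Amano lipase PS or Candida antarctica lipase B, pH 7 buffer/MTBE, stopped near 50% conversion, enzyme picked by screening for the needed antipode) hydrolyses one enantiomer to (1S,2R,5S)-2-hydroxy-1,5-dimethylbicyclo[3.3.0]octan-3-one F2, which is separated from the unreacted enantiomeric acetate. TMSCl and imidazole in CH2Cl2 then give 8. This replaces desymmetrisation by a kinetic resolution, costs half the material, and can deliver material of very high ee.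

Step 11 (allylbarium addition). The α-selectivity and Z-retention are established for simpler allylbariums; here the reagent carries a 2-methyl group, a benzylic CH2 and two aryl silyl ethers, and the ketone is enolisable and flanked by a silyloxy group. Fallback, setting out from 18 (with 8) and returning at 22: PhSO2Na in DMF converts 18 by SN2 into (2Z)-4-Ar-2-methylbut-2-en-1-yl phenyl sulfone F3. n-BuLi in THF at −78 °C gives its α-lithio derivative F4 (not isolated), a sulfonyl-stabilised carbanion that bonds only through the sulfonyl-bearing carbon, so the α/γ question disappears. Addition to 8 gives the silyl ether adduct F5 (not isolated), and citric acid in MeOH gives the sulfonyl diol F6. Pb(OAc)4 cleaves F6 to the β-keto sulfone aldehyde F7. SmI2 in THF/MeOH at −78 °C then removes the sulfonyl group through the samarium enolate, which is protonated on the α-carbon and gives 22.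

Step 14 (Nozaki–Hiyama–Kishi coupling). The aldehyde sits on a quaternary carbon next to a second quaternary carbon, and 22 carries an isomerisable β,γ-unsaturated ketone in a 1,5-relationship to the aldehyde, so a slow coupling leaves time for aldol closure. Fallback, setting out from 22 and returning at 28 (step 15 is then not needed): Zn(OTf)2, Et3N and 23 in toluene generate the alkynylzinc triflate F8 (not isolated), which adds to aldehydes but not to ketones and gives the propargylic diol F9. Ruthenium-catalysed redox isomerisation (RuCl(indenyl)(PPh3)2, In(OTf)3, camphorsulfonic acid, THF, 65 °C) then converts the secondary propargylic alcohol directly into the E-enone 28.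

**Further compounds**
F1 | step 4 | racemic 2-acetoxy-1,5-dimethylbicyclo[3.3.0]octan-3-one (acetoxy cis to the methyl groups; one enantiomer drawn) | C2[C@]1(C)CCC[C@]1(C)[C@@H](OC(C)=O)C2=O
F2 | step 4 | (1S,2R,5S)-2-hydroxy-1,5-dimethylbicyclo[3.3.0]octan-3-one | C2[C@]1(C)CCC[C@]1(C)[C@@H](O)C2=O
F3 | step 11 | (2Z)-4-[2,5-bis(tert-butyldimethylsilyloxy)-3-methylphenyl]-2-methylbut-2-en-1-yl phenyl sulfone | O=S(=O)(C/C(C)=C\Cc1cc(O[Si](C)(C)C(C)(C)C)cc(C)c1O[Si](C)(C)C(C)(C)C)c1ccccc1
F4 | step 11 | α-lithio derivative of the allylic sulfone | [Li]C(S(=O)(=O)c1ccccc1)/C(C)=C\Cc1cc(O[Si](C)(C)C(C)(C)C)cc(C)c1O[Si](C)(C)C(C)(C)C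
F5 | step 11 | silyl ether adduct: 3-[(2Z)-4-Ar-2-methyl-1-(phenylsulfonyl)but-2-en-1-yl]-1,5-dimethyl-2-(trimethylsilyloxy)bicyclo[3.3.0]octan-3-ol (sulfonyl-bearing carbon unassigned) | C2[C@]1(C)CCC[C@]1(C)[C@@H](O[Si](C)(C)C)[C@]2(O)C(S(=O)(=O)c3ccccc3)/C(C)=C\Cc1cc(O[Si](C)(C)C(C)(C)C)cc(C)c1O[Si](C)(C)C(C)(C)C
F6 | step 11 | sulfonyl diol: 3-[(2Z)-4-Ar-2-methyl-1-(phenylsulfonyl)but-2-en-1-yl]-1,5-dimethylbicyclo[3.3.0]octane-2,3-diol | C2[C@]1(C)CCC[C@]1(C)[C@@H](O)[C@]2(O)C(S(=O)(=O)c3ccccc3)/C(C)=C\Cc1cc(O[Si](C)(C)C(C)(C)C)cc(C)c1O[Si](C)(C)C(C)(C)C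
F7 | step 11 | β-keto sulfone aldehyde: (1S,2S)-2-[(4Z)-6-Ar-4-methyl-2-oxo-3-(phenylsulfonyl)hex-4-en-1-yl]-1,2-dimethylcyclopentane-1-carbaldehyde | C/C(=C/Cc1cc(O[Si](C)(C)C(C)(C)C)cc(C)c1O[Si](C)(C)C(C)(C)C)C(S(=O)(=O)c1ccccc1)C(=O)C[C@]1(C)CCC[C@]1(C)C=O
F8 | step 14 | (3-hydroxy-3-methylbut-1-yn-1-yl)zinc triflate | CC(C)(O)C#C[Zn]OS(=O)(=O)C(F)(F)F
F9 | step 14 | propargylic diol: (4Z)-6-Ar-1-[(1S,2S)-2-(1,4-dihydroxy-4-methylpent-2-yn-1-yl)-1,2-dimethylcyclopentyl]-4-methylhex-4-en-2-one | C/C(=C/Cc1cc(O[Si](C)(C)C(C)(C)C)cc(C)c1O[Si](C)(C)C(C)(C)C)CC(=O)C[C@]1(C)CCC[C@]1(C)C(O)C#CC(C)(C)O
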